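The readings were generated by integration with made-up constants; the scatter is artificial.

Take what is left in the larch run at 30.0 h: substrate 0%, target 3.4%. Target has fallen there from 8.0% at 10.0 h, when substrate stood at 2.6%, so ask how fast target goes with so little substrate left.

| flask | substrate | capture agent | gas | remark | time |
|---|---|---|---|---|---|
| larch | 10 mM | 5 mM | 0.32 mM (held) | run made earlier |  |
| elm | 10 mM | 7.5 mM | 0.32 mM (held) | run made earlier |  |
| flask | 10 mM | 10.0 mM | 0.32 mM (held) |  | 40 h |

| run | time / h | target / % | substrate / % |
|---|---|---|---|
| larch | 1.33 | 5.0 | 59.8 |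
| larch | 4.00 | 9.3 | 20.8 |
| larch | 10.0 | 8.0 | 2.6 |
| larch | 30.0 | 3.4 | 0 |
| elm | 1.33 | 5.3 | 59.6 |
| elm | 4.00 | 9.6 | 21.1 |
| elm | 10.0 | 8.7 | 2.2 |
| elm | 30.0 | 3.2 | 0.4 |

(standard deviation of a reading: 0.3 percentage points)

- when, up to 40 h, the flask holds most target
- the amount of target, in percent of the substrate charged, at that time

Try a loss proportional to the square of target (second order). The reciprocal of its concentration then climbs in a straight line, and the two larch readings give a slope of 84.6 L mol⁻¹ h⁻¹: call it the tail slope. The first two larch readings of substrate give a first-order rate of 0.396 h⁻¹.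

Now turn the settings. Raise capture agent: from larch at 5 mM to elm at 7.5 mM, the target reading at 4.00 h moves from 9.3% to 9.6%, about one scatter of 0.3 percentage points, so expect roughly that level in the flask. Then turn time: at that level, the tail slope gives a loss per unit of target of 0.0812 h⁻¹, and a rise and fall with these two rates peaks at ln(gain/loss)/(gain−loss), which I reckon at 5.04 h. The forecast differs from my reckoning: with a tail of 0.05 /h it says a later 6 h, with 9.9%, holding that "The capture step therefore looks saturated".

The flask peaks at 5.13 h with 9.74%.

    open intermediate ⇌ target + by-product (K = 0.00740 M, k = 0.740 h⁻¹)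
    open intermediate → side product (k = 4.20 h⁻¹)
    substrate + reagent ⇌ open intermediate (K = 4400 L mol⁻¹, k = 1300 L mol⁻¹ h⁻¹)
    open intermediate + capture agent → trapped intermediate (k = 23.0 L mol⁻¹ h⁻¹)
    gas ⇌ reagent, rate k5*(csat - [reagent]) (kL = 1100 h⁻¹)

In the flask, open intermediate has a half-life of 0.17 h by its step to side product alone and 0.94 h by the forward rate of its step to target alone, and at 40.0 h the flask holds 92.4% side product and 2.68% target. Carried from the flask's 4.93% at 20.0 h, the tail slope gives 2.69% at 40.0 h. Started from the best of 11.3% in the neighbour flask with 4.0 mM substrate, and assuming its peak falls near the flask's time, it gives 4.85% at 40.0 h; that neighbour flask then holds 5.20%.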